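**Retrosynthetic overview**
- **Feature:** ring B is a 1,2,3,5-tetrasubstituted benzene. C4a' (carbon), C8a' (O1') and C8' (OH) are adjacent, and C6' carries flavanone C2. Read as pyrone C3–C6 plus the two-carbon unit C4a'–C5', ring B is a 3,4-dioxygenated 2-pyrone with a one-carbon group on C6, joined to an alkyne through its C3 oxygen.
- **Late disconnections:** the benzyl ethers and the acetonide come off last. Ring C is opened at O1–C8a (aryl ether closure of a 1,3-diol) and at C2–C3 (aldol of the ring B aldehyde with a 2-bromoaryl methyl ketone). C2 is set by transfer hydrogenation of the derived 1,3-diketone.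
- **Key disconnection:** C4a'–C8a' and C5'–C6' are cut together. An intramolecular pyrone–alkyne (4+2) cycloaddition with loss of CO2 builds rings B and D in one operation.
- **Precursor:** the pyrone C3–O1' ether comes from Rh2(OAc)4-catalysed O–H insertion of a 3-diazopyran-2,4-dione into a tertiary alkynol. C3' and C4' of that alkynol are the two carbinol carbons of L-tartrate.
- **Order of rings:** pyrone (sacrificial), then B and D together, then C. Ring A is bought.

Key step: step 12

Remark: primed locants belong to the chroman unit (rings B and D) and unprimed ones to the flavanone core (rings A and C). ArB = (3R,4S)-8-benzyloxy-2,2-dimethyl-3,4-(isopropylidenedioxy)chroman-6-yl. Compounds 7 and 17 are taken as catalogue compounds (7 is otherwise one silylation away from methyl glycolate).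

Step 1
Reactants: 1 dimethyl (4R,5R)-2,2-dimethyl-1,3-dioxolane-4,5-dicarboxylate (dimethyl 2,3-O-isopropylidene-L-tartrate)
Product: 2 methyl (4R,5S)-5-(hydroxymethyl)-2,2-dimethyl-1,3-dioxolane-4-carboxylate
Conditions: NaBH4 (0.55 equiv), MeOH, 0 °C to rt; chromatography from unreacted 1 and the diol
Reagents that add atoms: none
Why: Borohydride reduction of an alkoxy-activated ester with a deficit of hydride should stop largely at the hydroxy ester, the C2 symmetry of 1 allows only one mono-product, and neither stereocentre is touched.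

Step 2
Reactants: 2 methyl (4R,5S)-5-(hydroxymethyl)-2,2-dimethyl-1,3-dioxolane-4-carboxylate
Product: 3 2-[(4R,5S)-5-(hydroxymethyl)-2,2-dimethyl-1,3-dioxolan-4-yl]propan-2-ol
Conditions: MeMgBr (4 equiv), THF, 0 °C to rt; aq NH4Cl
Reagents that add atoms: methylmagnesium bromide, C[Mg]Br
Why: Double Grignard addition to the ester (one further equivalent is spent on the free hydroxyl) builds the C2' gem-dimethyl carbinol without touching C3' or C4'.

Step 3
Reactants: 3 2-[(4R,5S)-5-(hydroxymethyl)-2,2-dimethyl-1,3-dioxolan-4-yl]propan-2-ol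
Product: 4 (4R,5R)-5-(2-hydroxypropan-2-yl)-2,2-dimethyl-1,3-dioxolane-4-carbaldehyde
Conditions: TEMPO (10 mol %), PhI(OAc)2 (1.1 equiv), CH2Cl2, rt
Reagents that add atoms: none
Why: The oxoammonium (TEMPO) oxidation takes the primary alcohol to the aldehyde and cannot oxidise the tertiary carbinol, while the trans-dioxolane blocks lactol formation and the trans aldehyde is the more stable epimer.

Step 4
Reactants: 4 (4R,5R)-5-(2-hydroxypropan-2-yl)-2,2-dimethyl-1,3-dioxolane-4-carbaldehyde
Product: 5 2-[(4R,5S)-5-ethynyl-2,2-dimethyl-1,3-dioxolan-4-yl]propan-2-ol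
Conditions: dimethyl (1-diazo-2-oxopropyl)phosphonate (1.3 equiv), K2CO3, MeOH, 0 °C to rt
Reagents that add atoms: dimethyl (1-diazo-2-oxopropyl)phosphonate, CC(=O)C(=[N+]=[N-])P(=O)(OC)OC
Why: The Ohira–Bestmann homologation converts the aldehyde into the terminal alkyne under mild carbonate conditions and adds the carbon that becomes C5', and the trans C3'/C4' relationship is also the thermodynamically preferred one.

Step 5
Reactants: 6 methyl acetoacetate; 7 methyl 2-[(tert-butyldimethylsilyl)oxy]acetate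
Product: 8 methyl 6-[(tert-butyldimethylsilyl)oxy]-3,5-dioxohexanoate
Conditions: 6 (2 equiv), NaH then n-BuLi, THF, 0 °C; 7, 0 °C to rt; AcOH quench
Reagents that add atoms: none
Why: In this dianion acylation (Weiler dianion) the terminal carbon of the acetoacetate dianion attacks the ester, and the future formyl carbon enters at the protected alcohol level so that no hot late-stage oxidation is needed next to the alkyne.

Step 6
Reactants: 8 methyl 6-[(tert-butyldimethylsilyl)oxy]-3,5-dioxohexanoate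
Product: 9 6-{[(tert-butyldimethylsilyl)oxy]methyl}-4-hydroxy-2H-pyran-2-one
Conditions: DBU, toluene, reflux; dilute citric acid wash
Reagents that add atoms: none
Why: Base-induced lactonisation of a 3,5-dioxo ester through its C5 enol is the standard entry to 6-substituted 4-hydroxy-2-pyrones.

Step 7
Reactants: 9 6-{[(tert-butyldimethylsilyl)oxy]methyl}-4-hydroxy-2H-pyran-2-one
Product: 10 3-diazo-6-{[(tert-butyldimethylsilyl)oxy]methyl}-2H-pyran-2,4(3H)-dione
Conditions: 4-acetamidobenzenesulfonyl azide, Et3N, MeCN, 0 °C to rt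
Reagents that add atoms: 4-acetamidobenzenesulfonyl azide, CC(=O)Nc1ccc(cc1)S(=O)(=O)N=[N+]=[N-]
Why: Regitz diazo transfer takes place at the acidic C3 position of the cyclic 1,3-dicarbonyl tautomer.

Step 8
Reactants: 5 2-[(4R,5S)-5-ethynyl-2,2-dimethyl-1,3-dioxolan-4-yl]propan-2-ol; 10 3-diazo-6-{[(tert-butyldimethylsilyl)oxy]methyl}-2H-pyran-2,4(3H)-dione
Product: 11 3-{2-[(4R,5S)-5-ethynyl-2,2-dimethyl-1,3-dioxolan-4-yl]propan-2-yloxy}-4-hydroxy-6-{[(tert-butyldimethylsilyl)oxy]methyl}-2H-pyran-2-one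
Conditions: Rh2(OAc)4 (2 mol %), 4 Å MS, PhF, 80 °C; 10 (1.3 equiv) added slowly
Reagents that add atoms: none
Why: In this Rh2(OAc)4-catalysed O–H insertion the electrophilic carbenoid is captured by the hydroxyl oxygen and proton transfer with enolisation gives the 3-alkoxy-4-hydroxy-2-pyrone, a reaction type that accepts tertiary alcohols, while the propargylic oxygen makes the terminal alkyne a poor competitor.

Step 9
Reactants: 11 3-{2-[(4R,5S)-5-ethynyl-2,2-dimethyl-1,3-dioxolan-4-yl]propan-2-yloxy}-4-hydroxy-6-{[(tert-butyldimethylsilyl)oxy]methyl}-2H-pyran-2-one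
Product: 12 4-benzyloxy-3-{2-[(4R,5S)-5-ethynyl-2,2-dimethyl-1,3-dioxolan-4-yl]propan-2-yloxy}-6-{[(tert-butyldimethylsilyl)oxy]methyl}-2H-pyran-2-one
Conditions: BnBr, K2CO3, DMF, rt
Reagents that add atoms: benzyl bromide, BrCc1ccccc1
Why: Williamson-type O-alkylation of the vinylogous acid with a benzylic halide under carbonate conditions normally favours the 4-alkoxy-2-pyrone, and C-alkylation is blocked at C3.

Step 10
Reactants: 12 4-benzyloxy-3-{2-[(4R,5S)-5-ethynyl-2,2-dimethyl-1,3-dioxolan-4-yl]propan-2-yloxy}-6-{[(tert-butyldimethylsilyl)oxy]methyl}-2H-pyran-2-one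
Product: 13 4-benzyloxy-3-{2-[(4R,5S)-5-ethynyl-2,2-dimethyl-1,3-dioxolan-4-yl]propan-2-yloxy}-6-(hydroxymethyl)-2H-pyran-2-one
Conditions: Et3N·3HF, THF, rt
Reagents that add atoms: none
Why: Fluoride cleavage of the primary silyl ether under buffered conditions leaves the acetonide, the pyrone and the alkyne intact.

Step 11
Reactants: 13 4-benzyloxy-3-{2-[(4R,5S)-5-ethynyl-2,2-dimethyl-1,3-dioxolan-4-yl]propan-2-yloxy}-6-(hydroxymethyl)-2H-pyran-2-one
Product: 14 4-benzyloxy-3-{2-[(4R,5S)-5-ethynyl-2,2-dimethyl-1,3-dioxolan-4-yl]propan-2-yloxy}-2-oxo-2H-pyran-6-carbaldehyde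
Conditions: Dess–Martin periodinane, CH2Cl2, 0 °C to rt
Reagents that add atoms: none
Why: Dess–Martin oxidation of the allylic-type primary alcohol gives the 6-formylpyrone at room temperature, far below the onset of cycloaddition.

Step 12
Reactants: 14 4-benzyloxy-3-{2-[(4R,5S)-5-ethynyl-2,2-dimethyl-1,3-dioxolan-4-yl]propan-2-yloxy}-2-oxo-2H-pyran-6-carbaldehyde
Product: 16 trans-fused acetonide of (3R,4S)-8-benzyloxy-3,4-dihydroxy-2,2-dimethylchroman-6-carbaldehyde (ArB–CHO), via bridged lactone cycloadduct 15 (not isolated)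
Conditions: 1,2-Cl2C6H4 (0.01 M, degassed), BHT (10 mol %), sealed tube, 180 °C
Reagents that add atoms: none
Why: The alkyne adds across C3 and C6 of the 2-pyrone in a concerted intramolecular (4+2) cycloaddition (internal alkyne carbon to C3 = C4a'–C8a', terminal carbon to C6 = C5'–C6') to give the 2-oxabicyclo[2.2.2]octadienone 15, which expels CO2 by a retro-(4+2) step at the same temperature and leaves benzene ring B. This is the known pyrone–alkyne Diels–Alder/decarboxylation benzannulation in its tethered form. Ring D closes as the six-membered tether ring of a type 1 intramolecular Diels–Alder reaction (tether atoms O1', C2', C3', C4'), and ring B closes as the new carbocycle of the cycloaddition and becomes aromatic when the lactone bridge leaves. No lasting stereocentre is formed, because both bridgeheads of 15 end as sp2 carbons, so attack on either pyrone face leads to 16, and C3' and C4' are not touched. The only selectivity needed is regiochemical and the tether secures it, since the internal alkyne carbon can reach only C3. The formyl group lowers the pyrone LUMO toward the unactivated alkyne, and the gem-dimethyl group and the trans-dioxolane hold the two arms gauche.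

Step 13
Reactants: 17 1-(2-bromo-4-hydroxyphenyl)ethan-1-one
Product: 18 1-[4-(benzyloxy)-2-bromophenyl]ethan-1-one
Conditions: BnBr, K2CO3, acetone, reflux
Reagents that add atoms: benzyl bromide, BrCc1ccccc1
Why: Williamson ether synthesis on an acidic para-acyl phenol.

Step 14
Reactants: 16 ArB–CHO; 18 1-[4-(benzyloxy)-2-bromophenyl]ethan-1-one
Product: 19 1-[4-(benzyloxy)-2-bromophenyl]-3-hydroxy-3-(ArB)propan-1-one (both carbinol epimers)
Conditions: 18, LiN(iPr)2, THF, −78 °C; 16; AcOH quench at −78 °C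
Reagents that add atoms: none
Why: Lithium enolate aldol addition to a non-enolisable aldehyde forms C2–C3, and the carbinol configuration does not matter because step 15 erases it.

Step 15
Reactants: 19 1-[4-(benzyloxy)-2-bromophenyl]-3-hydroxy-3-(ArB)propan-1-one
Product: 20 1-[4-(benzyloxy)-2-bromophenyl]-3-(ArB)propane-1,3-dione
Conditions: Dess–Martin periodinane, CH2Cl2, rt
Reagents that add atoms: none
Why: Dess–Martin oxidation of a β-hydroxy ketone gives the 1,3-diketone without retro-aldol cleavage or dehydration.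

Step 16
Reactants: 20 1-[4-(benzyloxy)-2-bromophenyl]-3-(ArB)propane-1,3-dione
Product: 21 (1S,3S)-1-[4-(benzyloxy)-2-bromophenyl]-3-(ArB)propane-1,3-diol
Conditions: RuCl[(S,S)-TsDPEN](p-cymene) (5 mol %), HCO2H–Et3N (5:2), EtOAc, 40 °C
Reagents that add atoms: none
Why: Noyori–Ikariya asymmetric transfer hydrogenation reduces both aryl ketones under catalyst control, the (S,S)-TsDPEN complex giving (S)-aryl carbinols in the sense known for acetophenone, so the future C2 is set as S (the future C4 is also S and is erased later), and formic acid makes the reduction irreversible.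

Step 17
Reactants: 21 (1S,3S)-1-[4-(benzyloxy)-2-bromophenyl]-3-(ArB)propane-1,3-diol
Product: 22 (2S,4S)-7-(benzyloxy)-2-(ArB)chroman-4-ol (2,4-cis)
Conditions: CuI (10 mol %), 1,10-phenanthroline (20 mol %), Cs2CO3, toluene, 110 °C
Reagents that add atoms: none
Why: In this intramolecular Ullmann-type C–O coupling only the ArB-carbinol oxygen can reach the C–Br carbon through a six-membered ring, and the C2–O bond is never broken, so the S configuration is retained.

Step 18
Reactants: 22 (2S,4S)-7-(benzyloxy)-2-(ArB)chroman-4-ol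
Product: 23 (2S)-7-(benzyloxy)-2-(ArB)chroman-4-one
Conditions: Dess–Martin periodinane, CH2Cl2, rt
Reagents that add atoms: none
Why: Dess–Martin oxidation of the benzylic C4 alcohol runs without base and so avoids the ring opening to the chalcone that would epimerise C2.

Step 19
Reactants: 23 (2S)-7-(benzyloxy)-2-(ArB)chroman-4-one
Product: 24 (2S)-7-(benzyloxy)-2-[(3R,4S)-8-(benzyloxy)-3,4-dihydroxy-2,2-dimethylchroman-6-yl]chroman-4-one
Conditions: AcOH–H2O (4:1), 40 °C
Reagents that add atoms: none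
Why: Acid hydrolysis of the strained trans-fused ketal proceeds by cleavage at the ketal carbon, so the C3'–O and C4'–O bonds and their configurations are kept.

Step 20
Reactants: 24 (2S)-7-(benzyloxy)-2-[(3R,4S)-8-(benzyloxy)-3,4-dihydroxy-2,2-dimethylchroman-6-yl]chroman-4-one
Product: 25 (2S)-7-hydroxy-2-[(3R,4S)-3,4,8-trihydroxy-2,2-dimethylchroman-6-yl]chroman-4-one (target)
Conditions: H2 (1 atm), 10% Pd/C, EtOAc, rt
Reagents that add atoms: none
Why: Hydrogenolysis of the two aryl benzyl ethers under neutral conditions is much faster than cleavage of the secondary benzylic C–O bonds at C2 and C4', and no base is present to epimerise C2.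

**Compound list**
1 | dimethyl (4R,5R)-2,2-dimethyl-1,3-dioxolane-4,5-dicarboxylate | COC(=O)[C@@H]1OC(C)(C)O[C@H]1C(=O)OC | starting material
2 | methyl (4R,5S)-5-(hydroxymethyl)-2,2-dimethyl-1,3-dioxolane-4-carboxylate | COC(=O)[C@@H]1OC(C)(C)O[C@H]1CO | intermediate
3 | 2-[(4R,5S)-5-(hydroxymethyl)-2,2-dimethyl-1,3-dioxolan-4-yl]propan-2-ol | CC(C)(O)[C@@H]1OC(C)(C)O[C@H]1CO | intermediate
4 | (4R,5R)-5-(2-hydroxypropan-2-yl)-2,2-dimethyl-1,3-dioxolane-4-carbaldehyde | CC(C)(O)[C@@H]1OC(C)(C)O[C@H]1C=O | intermediate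
5 | 2-[(4R,5S)-5-ethynyl-2,2-dimethyl-1,3-dioxolan-4-yl]propan-2-ol | CC(C)(O)[C@@H]1OC(C)(C)O[C@H]1C#C | intermediate
6 | methyl acetoacetate | COC(=O)CC(C)=O | starting material
7 | methyl 2-[(tert-butyldimethylsilyl)oxy]acetate | COC(=O)CO[Si](C)(C)C(C)(C)C | starting material
8 | methyl 6-[(tert-butyldimethylsilyl)oxy]-3,5-dioxohexanoate | COC(=O)CC(=O)CC(=O)CO[Si](C)(C)C(C)(C)C | intermediate
9 | 6-{[(tert-butyldimethylsilyl)oxy]methyl}-4-hydroxy-2H-pyran-2-one | O=C1C=C(O)C=C(CO[Si](C)(C)C(C)(C)C)O1 | intermediate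
10 | 3-diazo-6-{[(tert-butyldimethylsilyl)oxy]methyl}-2H-pyran-2,4(3H)-dione | O=C1OC(CO[Si](C)(C)C(C)(C)C)=CC(=O)C1=[N+]=[N-] | intermediate
11 | 3-(tert-alkoxy)-4-hydroxy-6-(silyloxymethyl)-2-pyrone (full name in step 8) | O=C1OC(CO[Si](C)(C)C(C)(C)C)=CC(O)=C1OC(C)(C)[C@@H]2OC(C)(C)O[C@H]2C#C | intermediate
12 | 4-benzyl ether of 11 | O=C1OC(CO[Si](C)(C)C(C)(C)C)=CC(OCc2ccccc2)=C1OC(C)(C)[C@@H]3OC(C)(C)O[C@H]3C#C | intermediate
13 | 6-(hydroxymethyl)pyrone from 12 | O=C1OC(CO)=CC(OCc2ccccc2)=C1OC(C)(C)[C@@H]3OC(C)(C)O[C@H]3C#C | intermediate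
14 | 4-benzyloxy-3-{2-[(4R,5S)-5-ethynyl-2,2-dimethyl-1,3-dioxolan-4-yl]propan-2-yloxy}-2-oxo-2H-pyran-6-carbaldehyde | O=C1OC(C=O)=CC(OCc2ccccc2)=C1OC(C)(C)[C@@H]3OC(C)(C)O[C@H]3C#C | intermediate
15 | bridged 2-oxabicyclo[2.2.2]octadienone cycloadduct (either bridgehead diastereomer, not isolated) | O=CC12OC(=O)C3(OC(C)(C)[C@@H]4OC(C)(C)O[C@H]4C3=C1)C(OCc5ccccc5)=C2 | intermediate
16 | trans-fused acetonide of (3R,4S)-8-benzyloxy-3,4-dihydroxy-2,2-dimethylchroman-6-carbaldehyde | CC1(C)Oc2c(OCc4ccccc4)cc(C=O)cc2[C@@H]3OC(C)(C)O[C@@H]13 | intermediate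
17 | 1-(2-bromo-4-hydroxyphenyl)ethan-1-one | CC(=O)c1ccc(O)cc1Br | starting material
18 | 1-[4-(benzyloxy)-2-bromophenyl]ethan-1-one | CC(=O)c1ccc(OCc2ccccc2)cc1Br | intermediate
19 | 1-[4-(benzyloxy)-2-bromophenyl]-3-hydroxy-3-(ArB)propan-1-one, carbinol epimers | CC1(C)Oc2c(OCc4ccccc4)cc(C(O)CC(=O)c5ccc(OCc6ccccc6)cc5Br)cc2[C@@H]3OC(C)(C)O[C@@H]13 | intermediate
20 | 1-[4-(benzyloxy)-2-bromophenyl]-3-(ArB)propane-1,3-dione | CC1(C)Oc2c(OCc4ccccc4)cc(C(=O)CC(=O)c5ccc(OCc6ccccc6)cc5Br)cc2[C@@H]3OC(C)(C)O[C@@H]13 | intermediate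
21 | (1S,3S)-1-[4-(benzyloxy)-2-bromophenyl]-3-(ArB)propane-1,3-diol | CC1(C)Oc2c(OCc4ccccc4)cc([C@@H](O)C[C@H](O)c5ccc(OCc6ccccc6)cc5Br)cc2[C@@H]3OC(C)(C)O[C@@H]13 | intermediate
22 | (2S,4S)-7-(benzyloxy)-2-(ArB)chroman-4-ol | CC1(C)Oc2c(OCc4ccccc4)cc([C@@H]5C[C@H](O)c6ccc(OCc7ccccc7)cc6O5)cc2[C@@H]3OC(C)(C)O[C@@H]13 | intermediate
23 | (2S)-7-(benzyloxy)-2-(ArB)chroman-4-one | CC1(C)Oc2c(OCc4ccccc4)cc([C@@H]5CC(=O)c6ccc(OCc7ccccc7)cc6O5)cc2[C@@H]3OC(C)(C)O[C@@H]13 | intermediate
24 | (2S)-7-(benzyloxy)-2-[(3R,4S)-8-(benzyloxy)-3,4-dihydroxy-2,2-dimethylchroman-6-yl]chroman-4-one | CC1(C)Oc2c(OCc4ccccc4)cc([C@@H]5CC(=O)c6ccc(OCc7ccccc7)cc6O5)cc2[C@H](O)[C@H]1O | intermediate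
25 | (2S)-7-hydroxy-2-[(3R,4S)-3,4,8-trihydroxy-2,2-dimethylchroman-6-yl]chroman-4-one | CC1(C)Oc2c(O)cc([C@@H]3CC(=O)c4ccc(O)cc4O3)cc2[C@H](O)[C@H]1O | target

**Step count**
- Total steps: 20.
- Longest linear sequence: 16 (steps 1–4, 8–12, 14–20).

**Steps most likely to fail**

**Step 12 (key step).**
- What may go wrong: cycloaddition of an unactivated terminal alkyne onto a pyrone that carries two oxygen donors may be slower than thermal breakdown. The likely breakdown paths are elimination at the tertiary C2'–O1' ether and degradation of the formyl group.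
- Fallback: the diene is retuned electronically instead of being heated harder. It sets out from 11.
- TsCl, Et3N, CH2Cl2 should give the 4-tosyloxypyrone silyl ether F1, in which the C4 donor has become an acceptor.
- Et3N·3HF should give the 4-tosyloxy-6-(hydroxymethyl)pyrone F2, and Dess–Martin oxidation the 6-formyl-4-tosyloxypyrone F3.
- This doubly acceptor-substituted pyrone should undergo the same tethered cycloaddition and CO2 loss at lower temperature (xylene, 110–140 °C) to give the 8-tosyloxychroman aldehyde F4.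
- KOH in MeOH–THF at 60 °C frees the 8-hydroxychroman aldehyde F5, and BnBr/K2CO3 in DMF comes back to the route at 16.

**Step 8.**
- What may go wrong: capture of the rhodium carbenoid by the hindered tertiary hydroxyl may lose out to attack on the alkyne, on the dioxolane oxygens or on traces of water.
- Fallback: the ether is made from the other side of the oxygen, by substitution at the non-stereogenic C2'. It sets out from 10 and 5.
- From 10, Rh2(OAc)4 in wet THF (insertion into unhindered water) should give the 3,4-dihydroxypyrone F6.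
- One equivalent of BnBr with KHCO3 in DMF should alkylate the far more acidic 4-OH to give the 4-benzyloxy-3-hydroxypyrone F7.
- From 5, Ph2PCl, Et3N and DMAP in THF should give the tertiary alkyl diphenylphosphinite F8.
- A Mukaiyama oxidation–reduction condensation of F7 with F8 and 2,6-dimethyl-1,4-benzoquinone in CH2Cl2 comes back to the route at 12.

**Step 17.**
- What may go wrong: coupling at the ortho-branched aryl bromide may be slow. Hydrodebromination and oxidation of the two benzylic alkoxides may then compete.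
- Fallback: ring C is closed by oxa-Michael addition and C2 is sorted afterwards. It sets out from 16.
- Claisen–Schmidt condensation with commercial 1-[4-(benzyloxy)-2-hydroxyphenyl]ethanone (KOH, EtOH, rt) should give the (E)-2'-hydroxychalcone F9.
- NaOAc in refluxing EtOH should close it to the flavanone as a mixture of C2 epimers F10.
- Transfer hydrogenation under kinetic resolution (Cp*RhCl[(S,S)-TsDPEN], HCO2H–Et3N, EtOAc) should reduce the (2S) epimer faster. Only for that epimer do the catalyst preference for an (S)-carbinol and the substrate preference for the 2,4-cis alcohol coincide. This comes back to the route at 22.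
- The unreacted (2R)-flavanone F11 is separated and re-equilibrated with NaOAc/EtOH to F10 for a further pass.

**Further compounds**
F1 | step 12 | 3-{2-[(4R,5S)-5-ethynyl-2,2-dimethyl-1,3-dioxolan-4-yl]propan-2-yloxy}-2-oxo-6-{[(tert-butyldimethylsilyl)oxy]methyl}-2H-pyran-4-yl 4-methylbenzenesulfonate | O=C1OC(CO[Si](C)(C)C(C)(C)C)=CC(OS(=O)(=O)c2ccc(C)cc2)=C1OC(C)(C)[C@@H]3OC(C)(C)O[C@H]3C#C
F2 | step 12 | 6-(hydroxymethyl) analogue of F1 | O=C1OC(CO)=CC(OS(=O)(=O)c2ccc(C)cc2)=C1OC(C)(C)[C@@H]3OC(C)(C)O[C@H]3C#C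
F3 | step 12 | 6-formyl analogue of F1 | O=C1OC(C=O)=CC(OS(=O)(=O)c2ccc(C)cc2)=C1OC(C)(C)[C@@H]3OC(C)(C)O[C@H]3C#C
F4 | step 12 | trans-fused acetonide of (3R,4S)-6-formyl-3,4-dihydroxy-2,2-dimethylchroman-8-yl 4-methylbenzenesulfonate | CC1(C)Oc2c(OS(=O)(=O)c4ccc(C)cc4)cc(C=O)cc2[C@@H]3OC(C)(C)O[C@@H]13
F5 | step 12 | trans-fused acetonide of (3R,4S)-3,4,8-trihydroxy-2,2-dimethylchroman-6-carbaldehyde | CC1(C)Oc2c(O)cc(C=O)cc2[C@@H]3OC(C)(C)O[C@@H]13
F6 | step 8 | 6-{[(tert-butyldimethylsilyl)oxy]methyl}-3,4-dihydroxy-2H-pyran-2-one | O=C1OC(CO[Si](C)(C)C(C)(C)C)=CC(O)=C1O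
F7 | step 8 | 4-(benzyloxy)-6-{[(tert-butyldimethylsilyl)oxy]methyl}-3-hydroxy-2H-pyran-2-one | O=C1OC(CO[Si](C)(C)C(C)(C)C)=CC(OCc2ccccc2)=C1O
F8 | step 8 | 2-[(4R,5S)-5-ethynyl-2,2-dimethyl-1,3-dioxolan-4-yl]propan-2-yl diphenylphosphinite | CC(C)(OP(c1ccccc1)c2ccccc2)[C@@H]3OC(C)(C)O[C@H]3C#C
F9 | step 17 | (E)-1-[4-(benzyloxy)-2-hydroxyphenyl]-3-(ArB)prop-2-en-1-one | CC1(C)Oc2c(OCc4ccccc4)cc(/C=C/C(=O)c5ccc(OCc6ccccc6)cc5O)cc2[C@@H]3OC(C)(C)O[C@@H]13
F10 | step 17 | 7-(benzyloxy)-2-(ArB)chroman-4-one, mixture of C2 epimers | CC1(C)Oc2c(OCc4ccccc4)cc(C5CC(=O)c6ccc(OCc7ccccc7)cc6O5)cc2[C@@H]3OC(C)(C)O[C@@H]13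
F11 | step 17 | (2R)-7-(benzyloxy)-2-(ArB)chroman-4-one | CC1(C)Oc2c(OCc4ccccc4)cc([C@H]5CC(=O)c6ccc(OCc7ccccc7)cc6O5)cc2[C@@H]3OC(C)(C)O[C@@H]13
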